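**Retrosynthetic overview**
1. Target 22 comes from tetra-MOM flavanone 21 by acidic MOM removal; 21 comes from 4-silyloxyflavan 19 by desilylation and oxidation of C4–OH to the C4 ketone.
2. Key disconnection: the aryl ether bond O1–C8a of ring C. O1 is the oxygen carried by the C2 stereocentre, and C8a is the ring A carbon para to the C6 prenyl group and meta to O5 and O7, so it maps onto the bromine-bearing carbon of symmetric 5-bromoresorcinol. Flavan 19 therefore comes from bromo alcohol 18 by palladium-catalysed intramolecular C–O coupling.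
3. 18 comes from a C3–C4 aldol bond between ring B methyl ketone 14 and ring A ortho-bromobenzaldehyde 7, then O4 silylation and CBS reduction, which sets C2 as S.
4. 7 comes from 5-bromoresorcinol 1 by two directed metalations (prenyl, then CHO); 14 comes from 4,6-dibromoresorcinol 8 by two Br–Li exchanges (prenyl, then acetyl).
5. Ring order: rings A and B are bought as arenes; ring C is the only ring formed, in step 10.

Key step: step 10

Remark: flavan numbering is used throughout. The C4 carbinol centre made in step 7 is not controlled, so compounds 16 to 20 are carried as pairs of C4 epimers that converge at the ketone in step 12.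

**Route**

Step 1
Reactants: 1 5-bromoresorcinol
Product: 2 1-bromo-3,5-bis(methoxymethoxy)benzene
Conditions: NaH (2.4 equiv), MOMCl (2.3 equiv), DMF, 0 °C → rt
Reagents that add atoms: chloromethyl methyl ether (MOMCl), COCCl
Why: Double Williamson etherification of the two phenoxides should give the bis-acetal, which protects the phenols and supplies the two coordinating groups that direct the metalation in step 2.

Step 2
Reactants: 2 1-bromo-3,5-bis(methoxymethoxy)benzene; 3 prenyl bromide
Product: 5 5-bromo-1,3-bis(methoxymethoxy)-2-(3-methylbut-2-en-1-yl)benzene, via aryllithium 4 (not isolated)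
Conditions: LiTMP (lithium 2,2,6,6-tetramethylpiperidide, 1.2 equiv), THF, −78 °C, 1 h; CuI (10 mol %); 3 (1.3 equiv), −78 → 0 °C
Reagents that add atoms: none
Why: Directed ortho-metalation: the hindered amide base does not undergo Br–Li exchange and should remove the proton between the two coordinating OMOM groups, the resulting aryllithium 4 has bromine para to lithium (no aryne pathway), and copper-catalysed allylic substitution at the primary carbon of prenyl bromide should give the linear prenyl arene.

Step 3
Reactants: 5 5-bromo-1,3-bis(methoxymethoxy)-2-(3-methylbut-2-en-1-yl)benzene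
Product: 7 6-bromo-2,4-bis(methoxymethoxy)-3-(3-methylbut-2-en-1-yl)benzaldehyde, via aryllithium 6 (not isolated)
Conditions: LiTMP (1.3 equiv), THF, −78 °C (5 added to the base), 30 min; DMF (3 equiv), −78 °C; then H2O
Reagents that add atoms: N,N-dimethylformamide, CN(C)C=O
Why: Directed ortho-metalation and formylation: the two remaining ring protons of 5 are equivalent by symmetry and each lies between a coordinating OMOM group and an acidifying bromine, so LiTMP at −78 °C should give the single aryllithium 6, which is persistent at this temperature and is trapped by DMF before LiBr can be lost.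

Step 4
Reactants: 8 4,6-dibromoresorcinol
Product: 9 1,5-dibromo-2,4-bis(methoxymethoxy)benzene
Conditions: NaH (2.4 equiv), MOMCl (2.3 equiv), DMF, 0 °C → rt
Reagents that add atoms: chloromethyl methyl ether (MOMCl), COCCl
Why: Double Williamson etherification of the phenoxides, as in step 1.

Step 5
Reactants: 9 1,5-dibromo-2,4-bis(methoxymethoxy)benzene; 3 prenyl bromide
Product: 11 1-bromo-2,4-bis(methoxymethoxy)-5-(3-methylbut-2-en-1-yl)benzene, via aryllithium 10 (not isolated)
Conditions: n-BuLi (1.0 equiv), THF, −78 °C, 20 min; CuI (10 mol %); 3 (1.3 equiv), −78 → 0 °C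
Reagents that add atoms: none
Why: Bromine–lithium exchange with one equivalent of n-BuLi at −78 °C is faster than any deprotonation and, the two bromines being equivalent, should give the single monolithio species 10, which is alkylated at the primary carbon of prenyl bromide under CuI catalysis.

Step 6
Reactants: 11 1-bromo-2,4-bis(methoxymethoxy)-5-(3-methylbut-2-en-1-yl)benzene; 12 N-methoxy-N-methylacetamide
Product: 14 1-[2,4-bis(methoxymethoxy)-5-(3-methylbut-2-en-1-yl)phenyl]ethan-1-one, via aryllithium 13 (not isolated)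
Conditions: n-BuLi (1.05 equiv), THF, −78 °C, 20 min; 12 (1.5 equiv), −78 → 0 °C; then H2O
Reagents that add atoms: none
Why: Second bromine–lithium exchange followed by Weinreb ketone synthesis: aryllithium 13 adds to the amide to give a chelated tetrahedral adduct that releases the methyl ketone only on aqueous work-up, so over-addition is avoided.

Step 7
Reactants: 14 1-[2,4-bis(methoxymethoxy)-5-(3-methylbut-2-en-1-yl)phenyl]ethan-1-one; 7 6-bromo-2,4-bis(methoxymethoxy)-3-(3-methylbut-2-en-1-yl)benzaldehyde
Product: 16 rac-3-[6-bromo-2,4-bis(methoxymethoxy)-3-(3-methylbut-2-en-1-yl)phenyl]-1-[2,4-bis(methoxymethoxy)-5-(3-methylbut-2-en-1-yl)phenyl]-3-hydroxypropan-1-one, via lithium enolate 15 (not isolated)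
Conditions: LDA (lithium diisopropylamide, 1.1 equiv), THF, −78 °C, 30 min; 7 (1.0 equiv), −78 °C, 1 h; AcOH (1.2 equiv) in THF at −78 °C
Reagents that add atoms: none
Why: Directed crossed aldol addition: LDA converts the methyl ketone into its only possible lithium enolate 15, which adds to the non-enolisable aldehyde 7, the cold acetic acid quench prevents retro-aldol and dehydration, and the new C4 carbinol centre forms as a racemate, which is accepted because it later becomes the carbonyl carbon.

Step 8
Reactants: 16 rac-aldol adduct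
Product: 17 rac-3-[6-bromo-2,4-bis(methoxymethoxy)-3-(3-methylbut-2-en-1-yl)phenyl]-1-[2,4-bis(methoxymethoxy)-5-(3-methylbut-2-en-1-yl)phenyl]-3-[(tert-butyldimethylsilyl)oxy]propan-1-one
Conditions: TBSOTf (1.3 equiv), 2,6-lutidine (2.5 equiv), CH2Cl2, −78 °C
Reagents that add atoms: tert-butyldimethylsilyl trifluoromethanesulfonate, CC(C)(C)[Si](C)(C)OS(=O)(=O)C(F)(F)F
Why: Silylation of the hindered secondary benzylic alcohol with a silyl triflate and a hindered pyridine base is fast at low temperature, outruns retro-aldol and elimination, and masks the C4 oxygen so that it cannot bind boron in step 9 or palladium in step 10.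

Step 9
Reactants: 17 rac-silyloxy ketone
Product: 18 (1S,3RS)-3-[6-bromo-2,4-bis(methoxymethoxy)-3-(3-methylbut-2-en-1-yl)phenyl]-1-[2,4-bis(methoxymethoxy)-5-(3-methylbut-2-en-1-yl)phenyl]-3-[(tert-butyldimethylsilyl)oxy]propan-1-ol (pair of C3 epimers)
Conditions: (R)-2-methyl-CBS-oxazaborolidine (20 mol %), catecholborane (1.8 equiv), toluene, −78 → −40 °C; then H2O
Reagents that add atoms: none
Why: Corey–Bakshi–Shibata reduction: the ketone binds the ring boron of the (R)-oxazaborolidine with the large aryl group turned away from the catalyst and hydride from the nitrogen-bound catecholborane is delivered to the Re face, which should set the carbinol (C2 of the flavan) as S under catalyst control in both C4 epimers, while catecholborane does not hydroborate the trisubstituted prenyl alkenes at this temperature.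

Step 10
Reactants: 18 (1S,3RS)-bromo alcohol
Product: 19 (2S,4RS)-4-[(tert-butyldimethylsilyl)oxy]-2-[2,4-bis(methoxymethoxy)-5-(3-methylbut-2-en-1-yl)phenyl]-5,7-bis(methoxymethoxy)-6-(3-methylbut-2-en-1-yl)chromane
Conditions: Pd(OAc)2 (5 mol %), 2-(di-tert-butylphosphino)-1,1'-binaphthyl (6 mol %), Cs2CO3 (1.5 equiv), toluene, 70 °C
Reagents that add atoms: none
Why: Pd(OAc)2 is reduced in the flask to a zerovalent palladium–phosphine complex that adds oxidatively into the C8a–Br bond, the only carbon–halogen bond; the C2 hydroxyl then binds the divalent arylpalladium bromide and is deprotonated by Cs2CO3 to a seven-membered arylpalladium alkoxide, and C–O reductive elimination forms O1–C8a. The closest known reaction type is the palladium-catalysed intramolecular etherification of aryl bromides with secondary alcohols to chromans (Buchwald–Hartwig C–O coupling). Ring C closes in this reductive elimination as a six-membered ring, by attack of the tethered oxygen on the aryl carbon through the seven-membered palladacycle. No stereocentre is created: the C2–O bond is never broken, so the S configuration from step 9 should be retained, and C4 stays as the epimer pair. The selectivity needed is C–O reductive elimination over beta-hydride elimination of the secondary benzylic alkoxide, which would give the C2 ketone and the debrominated arene; the bulky, electron-rich di-tert-butyl biaryl phosphine and the favourable six-membered closure secure it. The C4 oxygen is silylated so that it cannot bind palladium, and the insoluble carbonate in toluene keeps free alkoxide scarce, which disfavours silyl migration from O4 to the C2 oxygen.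

Step 11
Reactants: 19 (2S,4RS)-4-silyloxyflavan
Product: 20 (2S,4RS)-2-[2,4-bis(methoxymethoxy)-5-(3-methylbut-2-en-1-yl)phenyl]-5,7-bis(methoxymethoxy)-6-(3-methylbut-2-en-1-yl)chroman-4-ol
Conditions: Bu4NF (1.5 equiv), THF, 0 °C → rt; then H2O
Reagents that add atoms: none
Why: Fluoride-mediated silyl ether cleavage, driven by the Si–F bond, should free the C4 alcohol under non-acidic conditions that leave the MOM acetals, the prenyl alkenes and C2 untouched.

Step 12
Reactants: 20 (2S,4RS)-flavan-4-ol
Product: 21 (2S)-2-[2,4-bis(methoxymethoxy)-5-(3-methylbut-2-en-1-yl)phenyl]-5,7-bis(methoxymethoxy)-6-(3-methylbut-2-en-1-yl)chroman-4-one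
Conditions: Dess–Martin periodinane (1.5 equiv), NaHCO3 (5 equiv), CH2Cl2, 0 °C → rt
Reagents that add atoms: none
Why: Dess–Martin oxidation of the secondary benzylic alcohol should give the C4 ketone under buffered, near-neutral conditions, converging both C4 epimers to one compound without exposing the phenol-protected flavanone to base that could open ring C.

Step 13
Reactants: 21 (2S)-tetra-MOM flavanone
Product: 22 (2S)-2-[2,4-dihydroxy-5-(3-methylbut-2-en-1-yl)phenyl]-5,7-dihydroxy-6-(3-methylbut-2-en-1-yl)chroman-4-one (CNP0320454.1)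
Conditions: 3 M aq. HCl/MeOH (1:5), 40 °C
Reagents that add atoms: none
Why: Acid-catalysed methanolysis (transacetalisation) of the four aryl MOM acetals should release the phenols and dimethoxymethane, with moderate temperature and short reaction time chosen so that the C2–O1 bond is not ionised and the prenyl groups do not cyclise onto the neighbouring phenols.

**Compound list**
1 | 5-bromoresorcinol (5-bromobenzene-1,3-diol) | Oc1cc(O)cc(Br)c1 | starting material
2 | 1-bromo-3,5-bis(methoxymethoxy)benzene | COCOc1cc(Br)cc(OCOC)c1 | intermediate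
3 | prenyl bromide (1-bromo-3-methylbut-2-ene) | CC(C)=CCBr | starting material
4 | [4-bromo-2,6-bis(methoxymethoxy)phenyl]lithium | [Li]c1c(OCOC)cc(Br)cc1OCOC | intermediate
5 | 5-bromo-1,3-bis(methoxymethoxy)-2-(3-methylbut-2-en-1-yl)benzene | COCOc1cc(Br)cc(OCOC)c1CC=C(C)C | intermediate
6 | [2-bromo-4,6-bis(methoxymethoxy)-5-(3-methylbut-2-en-1-yl)phenyl]lithium | [Li]c1c(Br)cc(OCOC)c(CC=C(C)C)c1OCOC | intermediate
7 | 6-bromo-2,4-bis(methoxymethoxy)-3-(3-methylbut-2-en-1-yl)benzaldehyde | O=Cc1c(Br)cc(OCOC)c(CC=C(C)C)c1OCOC | intermediate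
8 | 4,6-dibromoresorcinol (4,6-dibromobenzene-1,3-diol) | Oc1cc(O)c(Br)cc1Br | starting material
9 | 1,5-dibromo-2,4-bis(methoxymethoxy)benzene | COCOc1cc(OCOC)c(Br)cc1Br | intermediate
10 | [5-bromo-2,4-bis(methoxymethoxy)phenyl]lithium | [Li]c1cc(Br)c(OCOC)cc1OCOC | intermediate
11 | 1-bromo-2,4-bis(methoxymethoxy)-5-(3-methylbut-2-en-1-yl)benzene | COCOc1cc(OCOC)c(CC=C(C)C)cc1Br | intermediate
12 | N-methoxy-N-methylacetamide | CC(=O)N(C)OC | starting material
13 | [2,4-bis(methoxymethoxy)-5-(3-methylbut-2-en-1-yl)phenyl]lithium | [Li]c1cc(CC=C(C)C)c(OCOC)cc1OCOC | intermediate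
14 | 1-[2,4-bis(methoxymethoxy)-5-(3-methylbut-2-en-1-yl)phenyl]ethan-1-one | CC(=O)c1cc(CC=C(C)C)c(OCOC)cc1OCOC | intermediate
15 | lithium 1-[2,4-bis(methoxymethoxy)-5-(3-methylbut-2-en-1-yl)phenyl]ethen-1-olate | [Li]OC(=C)c1cc(CC=C(C)C)c(OCOC)cc1OCOC | intermediate
16 | rac-3-[6-bromo-2,4-bis(methoxymethoxy)-3-(3-methylbut-2-en-1-yl)phenyl]-1-[2,4-bis(methoxymethoxy)-5-(3-methylbut-2-en-1-yl)phenyl]-3-hydroxypropan-1-one | O=C(CC(O)c1c(Br)cc(OCOC)c(CC=C(C)C)c1OCOC)c1cc(CC=C(C)C)c(OCOC)cc1OCOC | intermediate
17 | rac-3-[6-bromo-2,4-bis(methoxymethoxy)-3-(3-methylbut-2-en-1-yl)phenyl]-1-[2,4-bis(methoxymethoxy)-5-(3-methylbut-2-en-1-yl)phenyl]-3-[(tert-butyldimethylsilyl)oxy]propan-1-one | O=C(CC(O[Si](C)(C)C(C)(C)C)c1c(Br)cc(OCOC)c(CC=C(C)C)c1OCOC)c1cc(CC=C(C)C)c(OCOC)cc1OCOC | intermediate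
18 | (1S,3RS)-3-[6-bromo-2,4-bis(methoxymethoxy)-3-(3-methylbut-2-en-1-yl)phenyl]-1-[2,4-bis(methoxymethoxy)-5-(3-methylbut-2-en-1-yl)phenyl]-3-[(tert-butyldimethylsilyl)oxy]propan-1-ol, C3 epimer pair | O[C@@H](CC(O[Si](C)(C)C(C)(C)C)c1c(Br)cc(OCOC)c(CC=C(C)C)c1OCOC)c1cc(CC=C(C)C)c(OCOC)cc1OCOC | intermediate
19 | (2S,4RS)-4-[(tert-butyldimethylsilyl)oxy]-2-[2,4-bis(methoxymethoxy)-5-(3-methylbut-2-en-1-yl)phenyl]-5,7-bis(methoxymethoxy)-6-(3-methylbut-2-en-1-yl)chromane, C4 epimer pair | CC(C)(C)[Si](C)(C)OC1C[C@@H](c2cc(CC=C(C)C)c(OCOC)cc2OCOC)Oc2cc(OCOC)c(CC=C(C)C)c(OCOC)c21 | intermediate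
20 | (2S,4RS)-2-[2,4-bis(methoxymethoxy)-5-(3-methylbut-2-en-1-yl)phenyl]-5,7-bis(methoxymethoxy)-6-(3-methylbut-2-en-1-yl)chroman-4-ol, C4 epimer pair | OC1C[C@@H](c2cc(CC=C(C)C)c(OCOC)cc2OCOC)Oc2cc(OCOC)c(CC=C(C)C)c(OCOC)c21 | intermediate
21 | (2S)-2-[2,4-bis(methoxymethoxy)-5-(3-methylbut-2-en-1-yl)phenyl]-5,7-bis(methoxymethoxy)-6-(3-methylbut-2-en-1-yl)chroman-4-one | O=C1C[C@@H](c2cc(CC=C(C)C)c(OCOC)cc2OCOC)Oc2cc(OCOC)c(CC=C(C)C)c(OCOC)c21 | intermediate
22 | (2S)-2-[2,4-dihydroxy-5-(3-methylbut-2-en-1-yl)phenyl]-5,7-dihydroxy-6-(3-methylbut-2-en-1-yl)chroman-4-one | CC(C)=CCc1cc([C@@H]2CC(=O)c3c(cc(O)c(CC=C(C)C)c3O)O2)c(O)cc1O | target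

**Totals**
Total step count: 13.
Longest linear sequence: 10 steps (steps 1–3 then 7–13; the branch 4–6 then 7–13 is equally long).

**Steps most likely to fail**

Step 10. Beta-hydride elimination from the arylpalladium alkoxide may outrun C–O reductive elimination, which would oxidise the C2 carbinol and reduce the C8a–Br bond. Base-induced silyl migration from O4 to the C2 oxygen would also remove the nucleophile. The fallback closes ring C at O1–C2 instead and sets out from 17. Miyaura borylation (B2pin2, PdCl2(dppf), KOAc, 1,4-dioxane, 80 °C) should give the aryl pinacol boronate F1. Oxidation with NaBO3·4H2O in THF/H2O at rt should give the phenol F2. Reduction with the enantiomeric (S)-2-methyl-CBS-oxazaborolidine and catecholborane (toluene, −78 → −40 °C) should give the (1R)-carbinol F3. Mitsunobu etherification (PPh3, DIAD, THF, 0 °C) then joins the phenol oxygen to the carbinol carbon with inversion, so the (2S)-flavan is formed and the route is rejoined at 19.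

Step 3. The ortho-bromoaryllithium may lose LiBr to an aryne, bromine may migrate between lithiated and unlithiated arene, or the base may instead deprotonate the benzylic–allylic CH2 of the prenyl group. The fallback generates the aryl metal by halogen–magnesium exchange and sets out from 2. Bromination with NBS (1.0 equiv, MeCN, 0 °C), para to one OMOM group and ortho to bromine, should give the dibromide F4. Metalation between the OMOM groups (LiTMP, THF, −78 °C) and prenylation with 3 under CuI catalysis should give the prenylated dibromide F5. Treatment with i-PrMgCl·LiCl (THF, −20 °C) should exchange selectively the bromine flanked by the chelating OMOM group; the ortho-bromoaryl Grignard reagent does not eliminate at this temperature. Quenching with DMF rejoins the route at 7.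

Step 13. Acid may ionise or open the benzylic C2–O1 bond, assisted by the 2'- and 4'-oxygens, with erosion of the C2 configuration, or may cyclise a prenyl group onto the neighbouring phenol. The fallback removes the acetals without protic acid and sets out from 21. TMSOTf (8 equiv) and 2,2'-bipyridyl (12 equiv) in CH2Cl2 at 0 °C → rt should convert the four aryl MOM ethers into the tetrakis(trimethylsilyl) ether F6. Hydrolysis with water at pH 7 then frees the phenols and rejoins the route at 22.

**Further compounds**
F1 | step 10 | rac-1-[2,4-bis(methoxymethoxy)-5-(3-methylbut-2-en-1-yl)phenyl]-3-[2,4-bis(methoxymethoxy)-3-(3-methylbut-2-en-1-yl)-6-(4,4,5,5-tetramethyl-1,3,2-dioxaborolan-2-yl)phenyl]-3-[(tert-butyldimethylsilyl)oxy]propan-1-one | O=C(CC(O[Si](C)(C)C(C)(C)C)c1c(B2OC(C)(C)C(C)(C)O2)cc(OCOC)c(CC=C(C)C)c1OCOC)c1cc(CC=C(C)C)c(OCOC)cc1OCOC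
F2 | step 10 | rac-1-[2,4-bis(methoxymethoxy)-5-(3-methylbut-2-en-1-yl)phenyl]-3-[6-hydroxy-2,4-bis(methoxymethoxy)-3-(3-methylbut-2-en-1-yl)phenyl]-3-[(tert-butyldimethylsilyl)oxy]propan-1-one | O=C(CC(O[Si](C)(C)C(C)(C)C)c1c(O)cc(OCOC)c(CC=C(C)C)c1OCOC)c1cc(CC=C(C)C)c(OCOC)cc1OCOC
F3 | step 10 | (1R,3RS)-1-[2,4-bis(methoxymethoxy)-5-(3-methylbut-2-en-1-yl)phenyl]-3-[6-hydroxy-2,4-bis(methoxymethoxy)-3-(3-methylbut-2-en-1-yl)phenyl]-3-[(tert-butyldimethylsilyl)oxy]propan-1-ol | O[C@H](CC(O[Si](C)(C)C(C)(C)C)c1c(O)cc(OCOC)c(CC=C(C)C)c1OCOC)c1cc(CC=C(C)C)c(OCOC)cc1OCOC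
F4 | step 3 | 1,2-dibromo-3,5-bis(methoxymethoxy)benzene | COCOc1cc(OCOC)c(Br)c(Br)c1
F5 | step 3 | 1,2-dibromo-3,5-bis(methoxymethoxy)-4-(3-methylbut-2-en-1-yl)benzene | COCOc1cc(Br)c(Br)c(OCOC)c1CC=C(C)C
F6 | step 13 | (2S)-2-[5-(3-methylbut-2-en-1-yl)-2,4-bis(trimethylsilyloxy)phenyl]-6-(3-methylbut-2-en-1-yl)-5,7-bis(trimethylsilyloxy)chroman-4-one | O=C1C[C@@H](c2cc(CC=C(C)C)c(O[Si](C)(C)C)cc2O[Si](C)(C)C)Oc2cc(O[Si](C)(C)C)c(CC=C(C)C)c(O[Si](C)(C)C)c21
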